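**Strategy.** Ring A of the flavone carries oxygen at C5, C7 and C8a (O1), all ortho or para to C4a, the carbon holding the C4 carbonyl; each C–O bond can thus arise by fluoride displacement on one symmetrical 2,4,6-trifluorobenzoyl unit. The route rests on disconnecting C3–C4 and O1–C8a of the pyranone ring C. In one operation the enolate of a B-ring ketone is C-acylated and the resulting diketone enolate closes ring C by intramolecular SNAr, leaving two activated fluorines for later exchange. The enolate precursor is an aryl ketone ArC(=O)CH2OMOM bearing 3'-O-benzyl and 4'-O-MOM groups, so that the 3- and 4'-oxygens are later unmasked together for sulfation.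

Key step: step 6

Remark: the target is achiral (no stereocentre or stereogenic axis), so no enantiomer has to be selected; the only stereodescriptor in the route is the geometry of one enolate intermediate.
Remark: sulfate monoesters are written as free hydrogen sulfates, as in the target SMILES; the sulfated intermediate and the target would be handled as dipotassium salts, the free acid being liberated only by cold cation exchange.

Step 1
Reactants: 1 2-(benzyloxy)phenol
Product: 2 2-(benzyloxy)-4-bromophenol
Conditions: NBS (1.0 equiv), MeCN, 0 °C → rt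
Reagents that add atoms: N-bromosuccinimide, O=C1CCC(=O)N1Br
Why: Electrophilic aromatic bromination, in which the free hydroxyl is the strongest activating group and directs NBS to its unhindered para position (C4), so one equivalent at 0 °C should give the 4-bromide with little ortho- or dibromination.

Step 2
Reactants: 2 2-(benzyloxy)-4-bromophenol
Product: 3 2-(benzyloxy)-4-bromo-1-(methoxymethoxy)benzene
Conditions: MOMCl, i-Pr2NEt, CH2Cl2, 0 °C → rt
Reagents that add atoms: chloromethyl methyl ether, COCCl
Why: Williamson-type O-alkylation of the phenol by the reactive α-chloro ether under amine base (MOM protection), to which the aryl bromide and the benzyl ether are inert.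

Step 3
Reactants: 4 methyl glycolate
Product: 5 methyl 2-(methoxymethoxy)acetate
Conditions: MOMCl, i-Pr2NEt, CH2Cl2, 0 °C → rt
Reagents that add atoms: chloromethyl methyl ether, COCCl
Why: MOM protection of the primary alcohol with a hindered, non-nucleophilic amine base, which should leave the methyl ester untouched and avoid transesterification or self-condensation.

Step 4
Reactants: 5 methyl 2-(methoxymethoxy)acetate
Product: 6 N-methoxy-2-(methoxymethoxy)-N-methylacetamide
Conditions: MeNH(OMe)·HCl (1.5 equiv), i-PrMgCl (3 equiv), THF, −20 → 0 °C; aq. NH4Cl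
Reagents that add atoms: N,O-dimethylhydroxylamine hydrochloride, CNOC.Cl
Why: Ester aminolysis by the chloromagnesium amide of N,O-dimethylhydroxylamine (Weinreb amide formation), in which the low temperature and the fast amide transfer keep i-PrMgCl from attacking the ester.

Step 5
Reactants: 3 2-(benzyloxy)-4-bromo-1-(methoxymethoxy)benzene; 6 N-methoxy-2-(methoxymethoxy)-N-methylacetamide
Product: 9 1-[3-(benzyloxy)-4-(methoxymethoxy)phenyl]-2-(methoxymethoxy)ethan-1-one, via aryllithium 7 (not isolated), via tetrahedral lithium adduct 8 (not isolated)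
Conditions: n-BuLi (1.05 equiv), THF, −78 °C; then 6, −78 → 0 °C; sat. aq. NH4Cl
Reagents that add atoms: none
Why: Bromine–lithium exchange is faster at −78 °C than ortho-lithiation or benzylic deprotonation, and the aryllithium adds only once because the N-methoxy chelate 8 persists until the aqueous quench (Weinreb ketone synthesis).

Step 6
Reactants: 9 1-[3-(benzyloxy)-4-(methoxymethoxy)phenyl]-2-(methoxymethoxy)ethan-1-one; 10 2,4,6-trifluorobenzoyl chloride
Product: 13 2-[3-(benzyloxy)-4-(methoxymethoxy)phenyl]-5,7-difluoro-3-(methoxymethoxy)-4H-chromen-4-one, via lithium enolate 11 (not isolated), via 1,3-diketone 12 (not isolated)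
Conditions: LiHMDS (2.2 equiv), THF, −78 °C; then 10 (1.05 equiv), −78 °C → rt; then DMF co-solvent, 60 °C
Reagents that add atoms: none
Why: LiHMDS deprotonates the only enolisable position of 9 to give the Z-lithium enolate 11, held as a chelate by the α-MOM oxygen, which attacks acid chloride 10 through carbon (Claisen-type C-acylation, forming C3–C4) to give diketone 12, and the second equivalent of base converts 12 at once into its enolate. On warming, the enolate oxygen on the B-ring side adds to an ortho C–F carbon of the trifluorophenyl ring to give a Meisenheimer adduct stabilised by the adjacent C4 carbonyl and the remaining fluorines, and loss of fluoride forms O1–C8a. The closest known reaction type is the tandem enolate acylation–intramolecular SNAr of 2-halobenzoyl chlorides that delivers chromones and 4-quinolones (Grohe–Heitzer-type cycloacylation). Ring C closes as a six-membered ring by addition–elimination at an sp2 carbon, formally 6-endo-trig with respect to the C4a=C8a bond that relays the charge to the C4 carbonyl (6-exo-trig if the arene bond C8a=C8 is counted), both modes being allowed. No stereocentre is formed, so nothing has to be controlled in that respect. The step needs C- over O-acylation, which the lithium chelate in THF favours and which the excess enolate and base back up by re-acylating at carbon with any enol ester that forms, and it needs a single ring-closure outcome, which follows because both ortho fluorines of the acyl unit are equivalent and only the B-ring-side oxygen can reach an ortho carbon through a six-membered transition state.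

Step 7
Reactants: 13 2-[3-(benzyloxy)-4-(methoxymethoxy)phenyl]-5,7-difluoro-3-(methoxymethoxy)-4H-chromen-4-one
Product: 14 5,7-bis(benzyloxy)-2-[3-(benzyloxy)-4-(methoxymethoxy)phenyl]-3-(methoxymethoxy)-4H-chromen-4-one
Conditions: BnOH (5 equiv), NaH (4 equiv), THF, 0 °C → rt (all hydride consumed); then 13, DMSO, rt → 70 °C
Reagents that add atoms: benzyl alcohol (as its sodium alkoxide), OCc1ccccc1
Why: Two nucleophilic aromatic substitutions by addition–elimination (SNAr), possible because C7–F is para and C5–F ortho to C4a, which carries the C4 carbonyl, so both Meisenheimer adducts are stabilised, while MOM and benzyl ethers are inert to alkoxide.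

Step 8
Reactants: 14 5,7-bis(benzyloxy)-2-[3-(benzyloxy)-4-(methoxymethoxy)phenyl]-3-(methoxymethoxy)-4H-chromen-4-one
Product: 15 5,7-bis(benzyloxy)-2-[3-(benzyloxy)-4-hydroxyphenyl]-3-hydroxy-4H-chromen-4-one (3',5,7-tri-O-benzylquercetin)
Conditions: HCl (1.25 M in MeOH), THF, 40 °C
Reagents that add atoms: none
Why: Acid-catalysed transacetalisation (MOM cleavage) should free the 3- and 4'-hydroxyls, while the aryl benzyl ethers, of which the 5-O-benzyl peri to the carbonyl is the most acid-sensitive, should survive dilute methanolic HCl at 40 °C.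

Step 9
Reactants: 15 5,7-bis(benzyloxy)-2-[3-(benzyloxy)-4-hydroxyphenyl]-3-hydroxy-4H-chromen-4-one
Product: 16 5,7-bis(benzyloxy)-2-[3-(benzyloxy)-4-(sulfooxy)phenyl]-4-oxo-4H-chromen-3-yl hydrogen sulfate
Conditions: SO3·pyridine (8 equiv), pyridine, 50 °C; aq. KHCO3 work-up to the dipotassium salt
Reagents that add atoms: sulfur trioxide–pyridine complex, O=S(=O)([O-])[n+]1ccccc1
Why: O-Sulfation by sulfur trioxide transfer from its pyridine complex, where the 3- and 4'-hydroxyls are the only O–H groups present, so an excess of reagent can drive the hydrogen-bonded 3-OH to completion without a regiochemical issue.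

Step 10
Reactants: 16 5,7-bis(benzyloxy)-2-[3-(benzyloxy)-4-(sulfooxy)phenyl]-4-oxo-4H-chromen-3-yl hydrogen sulfate
Product: 17 quercetin 3,4'-bissulfate (5,7-dihydroxy-2-[3-hydroxy-4-(sulfooxy)phenyl]-4-oxo-4H-chromen-3-yl hydrogen sulfate)
Conditions: H2 (1 atm), 10% Pd/C, MeOH–H2O, rt, on the dipotassium salt; cold H+ cation exchange, freeze-drying
Reagents that add atoms: none
Why: Catalytic hydrogenolysis of the three aryl benzyl ethers over Pd/C, under which sulfate monoester salts are not reduced and the tetrasubstituted C2=C3 bond of the flavone should not be hydrogenated at one atmosphere and room temperature.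

**Compound list**

1 | 2-(benzyloxy)phenol | Oc1ccccc1OCc1ccccc1 | starting material
2 | 2-(benzyloxy)-4-bromophenol | Oc1ccc(Br)cc1OCc1ccccc1 | intermediate
3 | 2-(benzyloxy)-4-bromo-1-(methoxymethoxy)benzene | COCOc1ccc(Br)cc1OCc1ccccc1 | intermediate
4 | methyl glycolate (methyl 2-hydroxyacetate) | COC(=O)CO | starting material
5 | methyl 2-(methoxymethoxy)acetate | COCOCC(=O)OC | intermediate
6 | N-methoxy-2-(methoxymethoxy)-N-methylacetamide | COCOCC(=O)N(C)OC | intermediate
7 | [3-(benzyloxy)-4-(methoxymethoxy)phenyl]lithium | [Li]c1ccc(OCOC)c(OCc2ccccc2)c1 | intermediate (not isolated)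
8 | lithium 1-[3-(benzyloxy)-4-(methoxymethoxy)phenyl]-1-[methoxy(methyl)amino]-2-(methoxymethoxy)ethan-1-olate (racemic tetrahedral adduct; the centre is lost on collapse to the ketone) | [Li+].[O-]C(COCOC)(N(C)OC)c1ccc(OCOC)c(OCc2ccccc2)c1 | intermediate (not isolated)
9 | 1-[3-(benzyloxy)-4-(methoxymethoxy)phenyl]-2-(methoxymethoxy)ethan-1-one | COCOCC(=O)c1ccc(OCOC)c(OCc2ccccc2)c1 | intermediate
10 | 2,4,6-trifluorobenzoyl chloride | O=C(Cl)c1c(F)cc(F)cc1F | starting material
11 | lithium (Z)-1-[3-(benzyloxy)-4-(methoxymethoxy)phenyl]-2-(methoxymethoxy)ethen-1-olate | [Li+].[O-]/C(=C\OCOC)c1ccc(OCOC)c(OCc2ccccc2)c1 | intermediate (not isolated)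
12 | 1-[3-(benzyloxy)-4-(methoxymethoxy)phenyl]-2-(methoxymethoxy)-3-(2,4,6-trifluorophenyl)propane-1,3-dione (racemic in the diketo form; present in the flask as its lithium enolate; the centre becomes sp2 C3) | COCOC(C(=O)c1ccc(OCOC)c(OCc2ccccc2)c1)C(=O)c1c(F)cc(F)cc1F | intermediate (not isolated)
13 | 2-[3-(benzyloxy)-4-(methoxymethoxy)phenyl]-5,7-difluoro-3-(methoxymethoxy)-4H-chromen-4-one | COCOc1c(-c2ccc(OCOC)c(OCc3ccccc3)c2)oc2cc(F)cc(F)c2c1=O | intermediate
14 | 5,7-bis(benzyloxy)-2-[3-(benzyloxy)-4-(methoxymethoxy)phenyl]-3-(methoxymethoxy)-4H-chromen-4-one | COCOc1c(-c2ccc(OCOC)c(OCc3ccccc3)c2)oc2cc(OCc3ccccc3)cc(OCc3ccccc3)c2c1=O | intermediate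
15 | 5,7-bis(benzyloxy)-2-[3-(benzyloxy)-4-hydroxyphenyl]-3-hydroxy-4H-chromen-4-one | O=c1c(O)c(-c2ccc(O)c(OCc3ccccc3)c2)oc2cc(OCc3ccccc3)cc(OCc3ccccc3)c12 | intermediate
16 | 5,7-bis(benzyloxy)-2-[3-(benzyloxy)-4-(sulfooxy)phenyl]-4-oxo-4H-chromen-3-yl hydrogen sulfate | O=c1c(OS(=O)(=O)O)c(-c2ccc(OS(=O)(=O)O)c(OCc3ccccc3)c2)oc2cc(OCc3ccccc3)cc(OCc3ccccc3)c12 | intermediate
17 | quercetin 3,4'-bissulfate | O=c1c(OS(=O)(=O)O)c(-c2ccc(OS(=O)(=O)O)c(O)c2)oc2cc(O)cc(O)c12 | target

**Step count.** Total: 10 steps. Longest linear sequence: 8 steps (steps 1, 2, 5, 6, 7, 8, 9, 10 from 1; the branch from 4 through steps 3 and 4 is of equal length).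

**Steps most likely to fail**

Step 6. The enolate may be acylated at oxygen, or the amide base at nitrogen, so that the acid chloride is consumed without C–C bond formation; the lithium-chelated diketone enolate may also fail to reach the geometry needed for ring closure. The fallback sets out from 9 and 10 and comes back at 13; it separates the two bond formations and uses a C-selective acyl donor. Acid chloride 10 would be converted with 1H-benzotriazole and Et3N in CH2Cl2 into 1-(2,4,6-trifluorobenzoyl)-1H-benzotriazole F1. The lithium enolate of 9 (LiHMDS, THF, −78 °C) would be acylated by F1, a donor class known to give β-diketones from ketone enolates without enol ester formation, and diketone 12 would be isolated. Ring closure would then be carried out separately with K2CO3 in DMF at 60–80 °C, the established SNAr cyclisation of 2-fluoroaryl 1,3-diketones, to give 13.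

Step 7. The second fluoride exchange may stall once the first benzyloxy group has lowered the electrophilicity of ring A, or forcing conditions may lead to alkoxide attack at C2 and opening of the pyranone ring. The fallback sets out from 13 and comes back at 14. One equivalent of sodium benzyloxide in DMSO at 0 °C → rt should exchange only the para fluorine at C7 and give 7-(benzyloxy)-2-[3-(benzyloxy)-4-(methoxymethoxy)phenyl]-5-fluoro-3-(methoxymethoxy)-4H-chromen-4-one F2. The remaining peri fluorine would be replaced by a less basic, α-effect hydroxide surrogate (acetohydroxamic acid, K2CO3, DMSO, 80 °C; SNAr followed by Lossen-type fragmentation) to give 7-(benzyloxy)-2-[3-(benzyloxy)-4-(methoxymethoxy)phenyl]-5-hydroxy-3-(methoxymethoxy)-4H-chromen-4-one F3. O-Benzylation of the chelated 5-hydroxyl (BnBr, K2CO3, DMF, 60 °C) would then give 14.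

Step 9. Sulfation of the hydrogen-bonded 3-hydroxyl may remain incomplete, or a sulfate ester may be lost during isolation of the polar salt. The fallback sets out from 15 and comes back at 16. Both sulfates would be installed in protected, neutral form with 2,2,2-trichloroethyl chlorosulfate, Et3N and DMAP in THF, giving 5,7-bis(benzyloxy)-2-{3-(benzyloxy)-4-[(2,2,2-trichloroethoxy)sulfonyloxy]phenyl}-4-oxo-4H-chromen-3-yl 2,2,2-trichloroethyl sulfate F4, which can be purified on silica. Reductive removal of the trichloroethyl groups (Zn, HCO2NH4, MeOH, rt) would give 16 as its ammonium salt, ready for step 10.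

**Further compounds**

F1 | step 6 | 1-(2,4,6-trifluorobenzoyl)-1H-benzotriazole | O=C(c1c(F)cc(F)cc1F)n1nnc2ccccc21
F2 | step 7 | 7-(benzyloxy)-2-[3-(benzyloxy)-4-(methoxymethoxy)phenyl]-5-fluoro-3-(methoxymethoxy)-4H-chromen-4-one | COCOc1c(-c2ccc(OCOC)c(OCc3ccccc3)c2)oc2cc(OCc3ccccc3)cc(F)c2c1=O
F3 | step 7 | 7-(benzyloxy)-2-[3-(benzyloxy)-4-(methoxymethoxy)phenyl]-5-hydroxy-3-(methoxymethoxy)-4H-chromen-4-one | COCOc1c(-c2ccc(OCOC)c(OCc3ccccc3)c2)oc2cc(OCc3ccccc3)cc(O)c2c1=O
F4 | step 9 | 5,7-bis(benzyloxy)-2-{3-(benzyloxy)-4-[(2,2,2-trichloroethoxy)sulfonyloxy]phenyl}-4-oxo-4H-chromen-3-yl 2,2,2-trichloroethyl sulfate | O=c1c(OS(=O)(=O)OCC(Cl)(Cl)Cl)c(-c2ccc(OS(=O)(=O)OCC(Cl)(Cl)Cl)c(OCc3ccccc3)c2)oc2cc(OCc3ccccc3)cc(OCc3ccccc3)c12
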